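**Plan**
Lettering: rings A–G run from the 2,4,6-trihydroxyphenyl end. In rings B–G, C1 is the carbon whose oxygen leads back toward ring A; in ring A, C1 carries O–B.
Cuts: all hydroxyls are carried as benzyl ethers. Five aryl–oxygen bonds are cut (A C1–O, B C4–O, C C6–O, D C5–O, E C6–O), and ring G is cut at both ring bonds of its ether carbon (C1–C2 and C1–C6).
Enabling feature: in ring G the ether carbon C1 lies between two CH groups (C2, C6), while C3, C4 and C5 bear oxygen. C2–C6 with their three oxygens are therefore the five carbons of a 3,5-dioxygenated 4-pyranone, and C1, already bonded to the ring F oxygen, replaces the pyranone ring oxygen.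
Forward: ring F enters as an aryloxymethylphosphonium salt and ring G is built on it from the pyranone. Rings E, D, C, B and A then follow one at a time, each by Ullmann coupling of the chain phenol with a bromobenzaldehyde (23, 28, 23, 37, 37) and Baeyer–Villiger unmasking of the next phenol. One hydrogenolysis ends the route.
Stereochemistry: the target has no stereocentre, axis or configured alkene, so nothing has to be set.

Key step: step 8

Remark: 5, 27 and 35 are taken to be catalogue chemicals. The labile alkene geometries of 3 and of the phosphorus-side alkene in 18 and 19 are drawn without descriptors.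

Step 1
Reactants: 1 1,3-bis(benzyloxy)propan-2-ol
Product: 2 1,3-bis(benzyloxy)propan-2-one
Conditions: TEMPO (1 mol %), KBr (10 mol %), NaOCl (1.2 equiv), NaHCO3 buffer, CH2Cl2/H2O, 0 °C
Reagents that add atoms: none
Why: TEMPO/hypochlorite oxidation should turn the unhindered secondary alcohol into the ketone without touching the benzyl ethers.

Step 2
Reactants: 2 1,3-bis(benzyloxy)propan-2-one
Product: 4 3,5-bis(benzyloxy)-4H-pyran-4-one, via bis-enaminone 3 (not isolated)
Conditions: Me2NCH(OMe)2 (neat, excess), 110 °C; evaporate; 2 M HCl, THF, 60 °C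
Reagents that add atoms: N,N-dimethylformamide dimethyl acetal COC(OC)N(C)C; water O
Why: Both alkoxy-bearing methylene groups should condense with the amide acetal (enaminone formation), and acid hydrolysis of one enamine end followed by addition–elimination at the other closes the ring, which is the usual way from 1,3-disubstituted acetones to 3,5-disubstituted 4-pyranones.

Step 3
Reactants: 5 3,4,5-trihydroxybenzaldehyde
Product: 6 3,4,5-tris(benzyloxy)benzaldehyde
Conditions: BnBr (3.5 equiv), K2CO3, DMF, 60 °C, Ar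
Reagents that add atoms: benzyl bromide BrCc1ccccc1
Why: Exhaustive Williamson etherification of the three phenols is routine for gallic-type aldehydes.

Step 4
Reactants: 6 3,4,5-tris(benzyloxy)benzaldehyde
Product: 8 3,4,5-tris(benzyloxy)phenol, via aryl formate 7 (not isolated)
Conditions: mCPBA (1.3 equiv), CH2Cl2, 0 °C to rt; aq. Na2SO3 wash; K2CO3 (cat.), MeOH/THF, rt
Reagents that add atoms: mCPBA OOC(=O)c1cccc(Cl)c1
Why: Baeyer–Villiger oxidation with migration of the electron-rich aryl group gives the formate, and base-catalysed methanolysis frees the phenol.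

Step 5
Reactants: 8 3,4,5-tris(benzyloxy)phenol
Product: 9 2,6-bis(benzyloxy)-1,4-benzoquinone
Conditions: PhI(OAc)2 (1.1 equiv), MeCN/H2O, 0 °C
Reagents that add atoms: water O
Why: In this hypervalent-iodine oxidation of a 4-alkoxyphenol, water adds to the para carbon of the phenoxenium ion and the hemiketal expels benzyl alcohol, so only the central benzyl group is lost.

Step 6
Reactants: 9 2,6-bis(benzyloxy)-1,4-benzoquinone
Product: 11 4-(allyloxy)-2,6-bis(benzyloxy)phenol, via hydroquinone 10 (not isolated)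
Conditions: Na2S2O4, THF/H2O, rt; extract under Ar; allyl bromide (1.0 equiv), K2CO3 (1.1 equiv), DMF, 0 °C to rt
Reagents that add atoms: allyl bromide C=CCBr
Why: Dithionite reduction followed by Williamson mono-allylation should go to O4, which has no ortho substituent and is the more acidic hydroxyl, whereas O1 is flanked by and hydrogen-bonded to two benzyloxy groups; the air-sensitive hydroquinone is carried on crude.

Step 7
Reactants: 11 4-(allyloxy)-2,6-bis(benzyloxy)phenol; 12 triphenylphosphine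
Product: 14 {[4-(allyloxy)-2,6-bis(benzyloxy)phenoxy]methyl}triphenylphosphonium chloride, via chloromethyl ether 13 (not isolated)
Conditions: NaH, BrCH2Cl (10 equiv), THF, 0 to 60 °C; filter, evaporate; PPh3, toluene, 90 °C
Reagents that add atoms: bromochloromethane ClCBr
Why: SN2 displacement of bromide from excess BrCH2Cl is an established O-chloromethylation of 2,6-disubstituted phenols, whose flanking groups slow a second displacement, and quaternisation of PPh3 by the moisture-sensitive chloromethyl ether should precipitate the salt.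

Step 8
Reactants: 4 3,5-bis(benzyloxy)-4H-pyran-4-one; 14 {[4-(allyloxy)-2,6-bis(benzyloxy)phenoxy]methyl}triphenylphosphonium chloride
Product: 20 5-(allyloxy)-1,3-bis(benzyloxy)-2-{3,5-bis(benzyloxy)-4-[(tert-butyldimethylsilyl)oxy]phenoxy}benzene (F–G dimer), via silyloxypyrylium triflate 15 (not isolated), via aryloxymethylene ylide 16 (not isolated), via 2H-pyran adduct 17 (not isolated), via dienal phosphonium triflate 18 (not isolated), via dienal ylide 19 (not isolated)
Conditions: 4, t-BuMe2SiOSO2CF3 (1.0 equiv), CH2Cl2, 0 °C; separately 14, NaN(SiMe3)2 (1.0 equiv), THF, −78 °C (NaCl settles); pyrylium solution into ylide solution, −78 °C; NaN(SiMe3)2 (1.05 equiv), −78 °C to rt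
Reagents that add atoms: tert-butyldimethylsilyl trifluoromethanesulfonate CC(C)(C)[Si](C)(C)OS(=O)(=O)C(F)(F)F
Why: Proposed new method: silylation of the carbonyl oxygen of 4 gives the aromatic 4-silyloxypyrylium ion 15, the carbon of ylide 16 adds to its C2 (first new bond, G C1–C2) to give 2H-pyran 17, and 17 opens by a thermal 6π electrocyclic reaction to the cis-dienal phosphonium salt 18. The second equivalent of NaN(SiMe3)2 removes the remaining P–CH proton, and the vinylogous ylide 19 attacks the aldehyde carbon (former pyran C6), so ring G closes as a six-membered carbocycle by intramolecular Wittig olefination (second new bond, G C1=C6), with the former ring oxygen leaving on phosphorus as Ph3PO and aromatisation making the closure irreversible. The closest known reaction types are the conversion of 2,4,6-trisubstituted pyrylium salts into benzenes with alkylidenetriphenylphosphoranes and the silyl triflate activation of 4-pyranones and chromones toward carbon nucleophiles at C2; new here are their combination, the oxygen-substituted ylide and the 2,6-unsubstituted pyrylium ion. The site selectivity needed, C2 rather than C4 or silicon, should follow from the two benzyloxy groups flanking C4, from the bulk of the tert-butyl group on silicon, from removal of chloride as insoluble NaCl, and from the symmetry of 4, which makes C2 and C6 identical. The alkene next to the phosphorus-bearing carbon of 18 may first form with the chain turned outward, but the ring opening is reversible and the push–pull ylide 19 has low rotation barriers, so loss of Ph3PO should drain the mixture through the geometry that can close. No stereocentre survives, because both sp3 carbons of 17 end as sp2 carbons of ring G.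

Step 9
Reactants: 20 F–G dimer (allyl ether on F C1, silyl ether on G C4)
Product: 21 5-(allyloxy)-1,3-bis(benzyloxy)-2-[3,4,5-tris(benzyloxy)phenoxy]benzene
Conditions: CsF (2 equiv), BnBr (1.5 equiv), DMF, rt
Reagents that add atoms: benzyl bromide BrCc1ccccc1
Why: Fluoride desilylation with in situ Williamson benzylation of the phenoxide replaces the aryl silyl ether, which would not last through the basic couplings ahead, by a benzyl ether in one operation.

Step 10
Reactants: 21 5-(allyloxy)-1,3-bis(benzyloxy)-2-[3,4,5-tris(benzyloxy)phenoxy]benzene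
Product: 22 3,5-bis(benzyloxy)-4-[3,4,5-tris(benzyloxy)phenoxy]phenol (F–G phenol)
Conditions: Pd(PPh3)4 (5 mol %), morpholine (5 equiv), THF, rt
Reagents that add atoms: none
Why: In this Tsuji–Trost deallylation, zerovalent palladium ionises the allyl aryl ether to a π-allyl complex that morpholine intercepts, and benzyl and diaryl ethers are inert.

Step 11
Reactants: 6 3,4,5-tris(benzyloxy)benzaldehyde
Product: 23 2-bromo-3,4,5-tris(benzyloxy)benzaldehyde
Conditions: NBS (1.05 equiv), MeCN, rt, dark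
Reagents that add atoms: N-bromosuccinimide O=C1CCC(=O)N1Br
Why: In this electrophilic aromatic bromination the two free positions of 6 are equivalent, each ortho and para to a benzyloxy group, and polar dark conditions suppress benzylic radical bromination.

Step 12
Reactants: 22 F–G phenol; 23 2-bromo-3,4,5-tris(benzyloxy)benzaldehyde
Product: 24 3,4,5-tris(benzyloxy)-2-{3,5-bis(benzyloxy)-4-[3,4,5-tris(benzyloxy)phenoxy]phenoxy}benzaldehyde (E–F–G aldehyde)
Conditions: 23 (1.5 equiv), CuI (20 mol %), N,N-dimethylglycine hydrochloride (40 mol %), Cs2CO3 (2.5 equiv), dioxane, 100 °C, Ar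
Reagents that add atoms: none
Why: In this Ullmann-type diaryl ether coupling with monovalent copper, the unhindered F C1 phenol is the nucleophile and the C–Br bond of 23 is activated by its ortho formyl group, as in the classical couplings of 2-bromo-3,4,5-trialkoxybenzoyl compounds with phenols.

Step 13
Reactants: 24 E–F–G aldehyde
Product: 26 E–F–G phenol (OH at E C1), via trimer formate 25 (not isolated)
Conditions: mCPBA (1.3 equiv), CH2Cl2, 0 °C to rt; aq. Na2SO3 wash; K2CO3 (cat.), MeOH/THF, rt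
Reagents that add atoms: mCPBA OOC(=O)c1cccc(Cl)c1
Why: In this Baeyer–Villiger oxidation ring E, with an ortho aryloxy and a para benzyloxy group, migrates readily, and methanolysis of the formate frees the E C1 phenol.

Step 14
Reactants: 27 3-bromo-4,5-dihydroxybenzaldehyde
Product: 28 3-bromo-4,5-bis(benzyloxy)benzaldehyde
Conditions: BnBr (2.4 equiv), K2CO3, DMF, 60 °C
Reagents that add atoms: benzyl bromide BrCc1ccccc1
Why: This is a double Williamson etherification of a catechol.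

Step 15
Reactants: 26 E–F–G phenol; 28 3-bromo-4,5-bis(benzyloxy)benzaldehyde
Product: 29 D–E–F–G aldehyde (ring D: CHO at C1, OBn at C3 and C4, O–E at C5)
Conditions: 28 (1.5 equiv), CuI (20 mol %), N,N-dimethylglycine hydrochloride (40 mol %), Cs2CO3 (2.5 equiv), dioxane, 100 °C, Ar
Reagents that add atoms: none
Why: Ullmann-type coupling of 5-bromo-3,4-dialkoxybenzaldehydes with ortho-substituted phenols is a standard entry to such ethers, each partner here having only one ortho substituent.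

Step 16
Reactants: 29 D–E–F–G aldehyde
Product: 31 D–E–F–G phenol (OH at D C1), via tetramer formate 30 (not isolated)
Conditions: mCPBA (1.3 equiv), CH2Cl2, 0 °C to rt; aq. Na2SO3 wash; K2CO3 (cat.), MeOH/THF, rt
Reagents that add atoms: mCPBA OOC(=O)c1cccc(Cl)c1
Why: Baeyer–Villiger oxidation driven by the benzyloxy group para to the formyl carbon, followed by formate methanolysis, should free the D C1 phenol.

Step 17
Reactants: 31 D–E–F–G phenol; 23 2-bromo-3,4,5-tris(benzyloxy)benzaldehyde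
Product: 32 C–D–E–F–G aldehyde (ring C: CHO at C1, OBn at C3–C5, O–D at C6)
Conditions: 23 (1.5 equiv), CuI (20 mol %), N,N-dimethylglycine hydrochloride (40 mol %), Cs2CO3 (2.5 equiv), dioxane, 100 °C, Ar
Reagents that add atoms: none
Why: This Ullmann-type coupling pairs the partners as in step 12, an unhindered phenol (D C1, both neighbours CH) with the ortho-formyl-activated bromide.

Step 18
Reactants: 32 C–D–E–F–G aldehyde
Product: 34 C–D–E–F–G phenol (OH at C C1), via pentamer formate 33 (not isolated)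
Conditions: mCPBA (1.3 equiv), CH2Cl2, 0 °C to rt; aq. Na2SO3 wash; K2CO3 (cat.), MeOH/THF, rt
Reagents that add atoms: mCPBA OOC(=O)c1cccc(Cl)c1
Why: Baeyer–Villiger oxidation and formate methanolysis proceed as in step 13 on an identically substituted ring.

Step 19
Reactants: 35 4-bromo-3,5-dimethoxybenzaldehyde
Product: 36 4-bromo-3,5-dihydroxybenzaldehyde
Conditions: BBr3 (3 equiv), CH2Cl2, −78 °C to rt; H2O
Reagents that add atoms: none
Why: Lewis-acid cleavage of aryl methyl ethers with BBr3 tolerates the aryl bromide, and the aldehyde is restored on aqueous work-up.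

Step 20
Reactants: 36 4-bromo-3,5-dihydroxybenzaldehyde
Product: 37 4-bromo-3,5-bis(benzyloxy)benzaldehyde
Conditions: BnBr (2.4 equiv), K2CO3, DMF, 60 °C
Reagents that add atoms: benzyl bromide BrCc1ccccc1
Why: This is a double Williamson etherification.

Step 21
Reactants: 34 C–D–E–F–G phenol; 37 4-bromo-3,5-bis(benzyloxy)benzaldehyde
Product: 38 B–C–D–E–F–G aldehyde (ring B: CHO at C1, OBn at C3 and C5, O–C at C4)
Conditions: 37 (2 equiv), CuI (30 mol %), picolinic acid (60 mol %), K3PO4 (3 equiv), DMSO/dioxane, 100 °C, Ar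
Reagents that add atoms: none
Why: This Ullmann-type coupling uses the picolinic acid conditions devised for ortho-substituted partners, the para formyl group making the flanked C–Br bond of 37 more willing toward monovalent copper and the small bromide being used in excess.

Step 22
Reactants: 38 B–C–D–E–F–G aldehyde
Product: 40 B–C–D–E–F–G phenol (OH at B C1), via hexamer formate 39 (not isolated)
Conditions: mCPBA (1.5 equiv), CH2Cl2, 0 °C to rt; aq. Na2SO3 wash; K2CO3 (cat.), MeOH/THF, rt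
Reagents that add atoms: mCPBA OOC(=O)c1cccc(Cl)c1
Why: Baeyer–Villiger oxidation of a 4-aryloxybenzaldehyde is known to give the aryl formate, which methanolysis converts into the phenol.

Step 23
Reactants: 40 B–C–D–E–F–G phenol; 37 4-bromo-3,5-bis(benzyloxy)benzaldehyde
Product: 41 A–G heptamer aldehyde (ring A: O–B at C1, OBn at C2 and C6, CHO at C4)
Conditions: 37 (2 equiv), CuI (30 mol %), picolinic acid (60 mol %), K3PO4 (3 equiv), DMSO/dioxane, 100 °C, Ar
Reagents that add atoms: none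
Why: This Ullmann-type coupling runs as in step 21 but is easier, since the B C1 phenol has hydrogen on both neighbouring carbons.

Step 24
Reactants: 41 A–G heptamer aldehyde
Product: 43 A–G heptamer phenol (OH at A C4, seventeen benzyl ethers), via heptamer formate 42 (not isolated)
Conditions: mCPBA (1.5 equiv), CH2Cl2, 0 °C to rt; aq. Na2SO3 wash; K2CO3 (cat.), MeOH/THF, rt
Reagents that add atoms: mCPBA OOC(=O)c1cccc(Cl)c1
Why: Baeyer–Villiger oxidation and formate methanolysis as in step 22 install the last oxygen of the target, at A C4.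

Step 25
Reactants: 43 A–G heptamer phenol
Product: 44 CNP0130704.0 (target)
Conditions: H2 (1 atm), Pd(OH)2/C, THF/MeOH, rt; filtration and evaporation under Ar
Reagents that add atoms: none
Why: Catalytic hydrogenolysis should cleave all seventeen benzyl ethers and leave the six diaryl ethers intact, giving only toluene beside the air-sensitive polyphenol.

**Compound list**
1 | 1,3-bis(benzyloxy)propan-2-ol | OC(COCc1ccccc1)COCc1ccccc1 | starting material
2 | 1,3-bis(benzyloxy)propan-2-one | O=C(COCc1ccccc1)COCc1ccccc1 | intermediate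
3 | 2,4-bis(benzyloxy)-1,5-bis(dimethylamino)penta-1,4-dien-3-one (push–pull alkenes, geometry labile) | CN(C)C=C(OCc1ccccc1)C(=O)C(OCc1ccccc1)=CN(C)C | intermediate
4 | 3,5-bis(benzyloxy)-4H-pyran-4-one | O=C1C(OCc9ccccc9)=COC=C1OCc9ccccc9 | intermediate
5 | 3,4,5-trihydroxybenzaldehyde | O=Cc1cc(O)c(O)c(O)c1 | starting material
6 | 3,4,5-tris(benzyloxy)benzaldehyde | O=Cc1cc(OCc9ccccc9)c(OCc9ccccc9)c(OCc9ccccc9)c1 | intermediate
7 | 3,4,5-tris(benzyloxy)phenyl formate | O=COc1cc(OCc9ccccc9)c(OCc9ccccc9)c(OCc9ccccc9)c1 | intermediate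
8 | 3,4,5-tris(benzyloxy)phenol | Oc1cc(OCc9ccccc9)c(OCc9ccccc9)c(OCc9ccccc9)c1 | intermediate
9 | 2,6-bis(benzyloxy)-1,4-benzoquinone | O=C1C=C(OCc9ccccc9)C(=O)C(OCc9ccccc9)=C1 | intermediate
10 | 2,6-bis(benzyloxy)benzene-1,4-diol | Oc1cc(OCc9ccccc9)c(O)c(OCc9ccccc9)c1 | intermediate
11 | 4-(allyloxy)-2,6-bis(benzyloxy)phenol | C=CCOc1cc(OCc9ccccc9)c(O)c(OCc9ccccc9)c1 | intermediate
12 | triphenylphosphine | c1ccc(cc1)P(c1ccccc1)c1ccccc1 | starting material
13 | 5-(allyloxy)-1,3-bis(benzyloxy)-2-(chloromethoxy)benzene | C=CCOc1cc(OCc9ccccc9)c(OCCl)c(OCc9ccccc9)c1 | intermediate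
14 | {[4-(allyloxy)-2,6-bis(benzyloxy)phenoxy]methyl}triphenylphosphonium chloride | C=CCOc1cc(OCc9ccccc9)c(OC[P+](c9ccccc9)(c9ccccc9)c9ccccc9)c(OCc9ccccc9)c1.[Cl-] | intermediate
15 | 3,5-bis(benzyloxy)-4-[(tert-butyldimethylsilyl)oxy]pyrylium triflate | CC(C)(C)[Si](C)(C)Oc1c(OCc9ccccc9)c[o+]cc1OCc9ccccc9.[O-]S(=O)(=O)C(F)(F)F | intermediate
16 | {[4-(allyloxy)-2,6-bis(benzyloxy)phenoxy]methylidene}triphenylphosphorane | C=CCOc1cc(OCc9ccccc9)c(OC=P(c9ccccc9)(c9ccccc9)c9ccccc9)c(OCc9ccccc9)c1 | intermediate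
17 | 2H-pyran adduct: phosphonium triflate whose P–CH(OAr) carbon is bonded to C2 of 3,5-bis(benzyloxy)-4-silyloxy-2H-pyran (mixture of diastereomers, both sp3 centres are lost later) | C=CCOc1cc(OCc9ccccc9)c(OC(C2OC=C(OCc9ccccc9)C(O[Si](C)(C)C(C)(C)C)=C2OCc9ccccc9)[P+](c9ccccc9)(c9ccccc9)c9ccccc9)c(OCc9ccccc9)c1.[O-]S(=O)(=O)C(F)(F)F | intermediate
18 | ring-opened cis-dienal phosphonium triflate, OHC–C(OBn)=C(OTBS)–C(OBn)=CH–CH(OAr)–PPh3+ | C=CCOc1cc(OCc9ccccc9)c(OC(C=C(OCc9ccccc9)/C(O[Si](C)(C)C(C)(C)C)=C(/OCc9ccccc9)C=O)[P+](c9ccccc9)(c9ccccc9)c9ccccc9)c(OCc9ccccc9)c1.[O-]S(=O)(=O)C(F)(F)F | intermediate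
19 | dienal ylide (18 deprotonated at the phosphorus-bearing carbon) | C=CCOc1cc(OCc9ccccc9)c(OC(C=C(OCc9ccccc9)/C(O[Si](C)(C)C(C)(C)C)=C(/OCc9ccccc9)C=O)=P(c9ccccc9)(c9ccccc9)c9ccccc9)c(OCc9ccccc9)c1 | intermediate
20 | F–G dimer, allyl ether on F C1 and TBS ether on G C4 | C=CCOc1cc(OCc9ccccc9)c(Oc2cc(OCc9ccccc9)c(O[Si](C)(C)C(C)(C)C)c(OCc9ccccc9)c2)c(OCc9ccccc9)c1 | intermediate
21 | F–G dimer, allyl ether on F C1, ring G tribenzylated | C=CCOc1cc(OCc9ccccc9)c(Oc2cc(OCc9ccccc9)c(OCc9ccccc9)c(OCc9ccccc9)c2)c(OCc9ccccc9)c1 | intermediate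
22 | F–G phenol, 3,5-bis(benzyloxy)-4-[3,4,5-tris(benzyloxy)phenoxy]phenol | Oc4cc(OCc9ccccc9)c(Oc5cc(OCc9ccccc9)c(OCc9ccccc9)c(OCc9ccccc9)c5)c(OCc9ccccc9)c4 | intermediate
23 | 2-bromo-3,4,5-tris(benzyloxy)benzaldehyde | O=Cc1cc(OCc9ccccc9)c(OCc9ccccc9)c(OCc9ccccc9)c1Br | intermediate
24 | E–F–G aldehyde (CHO at E C1) | O=Cc3cc(OCc9ccccc9)c(OCc9ccccc9)c(OCc9ccccc9)c3Oc4cc(OCc9ccccc9)c(Oc5cc(OCc9ccccc9)c(OCc9ccccc9)c(OCc9ccccc9)c5)c(OCc9ccccc9)c4 | intermediate
25 | E–F–G formate (OCHO at E C1) | O=COc3cc(OCc9ccccc9)c(OCc9ccccc9)c(OCc9ccccc9)c3Oc4cc(OCc9ccccc9)c(Oc5cc(OCc9ccccc9)c(OCc9ccccc9)c(OCc9ccccc9)c5)c(OCc9ccccc9)c4 | intermediate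
26 | E–F–G phenol (OH at E C1) | Oc3cc(OCc9ccccc9)c(OCc9ccccc9)c(OCc9ccccc9)c3Oc4cc(OCc9ccccc9)c(Oc5cc(OCc9ccccc9)c(OCc9ccccc9)c(OCc9ccccc9)c5)c(OCc9ccccc9)c4 | intermediate
27 | 3-bromo-4,5-dihydroxybenzaldehyde | O=Cc1cc(O)c(O)c(Br)c1 | starting material
28 | 3-bromo-4,5-bis(benzyloxy)benzaldehyde | O=Cc1cc(OCc9ccccc9)c(OCc9ccccc9)c(Br)c1 | intermediate
29 | D–E–F–G aldehyde (CHO at D C1) | O=Cc2cc(OCc9ccccc9)c(OCc9ccccc9)c(Oc3cc(OCc9ccccc9)c(OCc9ccccc9)c(OCc9ccccc9)c3Oc4cc(OCc9ccccc9)c(Oc5cc(OCc9ccccc9)c(OCc9ccccc9)c(OCc9ccccc9)c5)c(OCc9ccccc9)c4)c2 | intermediate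
30 | D–E–F–G formate (OCHO at D C1) | O=COc2cc(OCc9ccccc9)c(OCc9ccccc9)c(Oc3cc(OCc9ccccc9)c(OCc9ccccc9)c(OCc9ccccc9)c3Oc4cc(OCc9ccccc9)c(Oc5cc(OCc9ccccc9)c(OCc9ccccc9)c(OCc9ccccc9)c5)c(OCc9ccccc9)c4)c2 | intermediate
31 | D–E–F–G phenol (OH at D C1) | Oc2cc(OCc9ccccc9)c(OCc9ccccc9)c(Oc3cc(OCc9ccccc9)c(OCc9ccccc9)c(OCc9ccccc9)c3Oc4cc(OCc9ccccc9)c(Oc5cc(OCc9ccccc9)c(OCc9ccccc9)c(OCc9ccccc9)c5)c(OCc9ccccc9)c4)c2 | intermediate
32 | C–D–E–F–G aldehyde (CHO at C C1) | O=Cc1cc(OCc9ccccc9)c(OCc9ccccc9)c(OCc9ccccc9)c1Oc2cc(OCc9ccccc9)c(OCc9ccccc9)c(Oc3cc(OCc9ccccc9)c(OCc9ccccc9)c(OCc9ccccc9)c3Oc4cc(OCc9ccccc9)c(Oc5cc(OCc9ccccc9)c(OCc9ccccc9)c(OCc9ccccc9)c5)c(OCc9ccccc9)c4)c2 | intermediate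
33 | C–D–E–F–G formate (OCHO at C C1) | O=COc1cc(OCc9ccccc9)c(OCc9ccccc9)c(OCc9ccccc9)c1Oc2cc(OCc9ccccc9)c(OCc9ccccc9)c(Oc3cc(OCc9ccccc9)c(OCc9ccccc9)c(OCc9ccccc9)c3Oc4cc(OCc9ccccc9)c(Oc5cc(OCc9ccccc9)c(OCc9ccccc9)c(OCc9ccccc9)c5)c(OCc9ccccc9)c4)c2 | intermediate
34 | C–D–E–F–G phenol (OH at C C1) | Oc1cc(OCc9ccccc9)c(OCc9ccccc9)c(OCc9ccccc9)c1Oc2cc(OCc9ccccc9)c(OCc9ccccc9)c(Oc3cc(OCc9ccccc9)c(OCc9ccccc9)c(OCc9ccccc9)c3Oc4cc(OCc9ccccc9)c(Oc5cc(OCc9ccccc9)c(OCc9ccccc9)c(OCc9ccccc9)c5)c(OCc9ccccc9)c4)c2 | intermediate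
35 | 4-bromo-3,5-dimethoxybenzaldehyde | O=Cc1cc(OC)c(Br)c(OC)c1 | starting material
36 | 4-bromo-3,5-dihydroxybenzaldehyde | O=Cc1cc(O)c(Br)c(O)c1 | intermediate
37 | 4-bromo-3,5-bis(benzyloxy)benzaldehyde | O=Cc1cc(OCc9ccccc9)c(Br)c(OCc9ccccc9)c1 | intermediate
38 | B–C–D–E–F–G aldehyde (CHO at B C1) | O=Cc6cc(OCc9ccccc9)c(Oc1cc(OCc9ccccc9)c(OCc9ccccc9)c(OCc9ccccc9)c1Oc2cc(OCc9ccccc9)c(OCc9ccccc9)c(Oc3cc(OCc9ccccc9)c(OCc9ccccc9)c(OCc9ccccc9)c3Oc4cc(OCc9ccccc9)c(Oc5cc(OCc9ccccc9)c(OCc9ccccc9)c(OCc9ccccc9)c5)c(OCc9ccccc9)c4)c2)c(OCc9ccccc9)c6 | intermediate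
39 | B–C–D–E–F–G formate (OCHO at B C1) | O=COc6cc(OCc9ccccc9)c(Oc1cc(OCc9ccccc9)c(OCc9ccccc9)c(OCc9ccccc9)c1Oc2cc(OCc9ccccc9)c(OCc9ccccc9)c(Oc3cc(OCc9ccccc9)c(OCc9ccccc9)c(OCc9ccccc9)c3Oc4cc(OCc9ccccc9)c(Oc5cc(OCc9ccccc9)c(OCc9ccccc9)c(OCc9ccccc9)c5)c(OCc9ccccc9)c4)c2)c(OCc9ccccc9)c6 | intermediate
40 | B–C–D–E–F–G phenol (OH at B C1) | Oc6cc(OCc9ccccc9)c(Oc1cc(OCc9ccccc9)c(OCc9ccccc9)c(OCc9ccccc9)c1Oc2cc(OCc9ccccc9)c(OCc9ccccc9)c(Oc3cc(OCc9ccccc9)c(OCc9ccccc9)c(OCc9ccccc9)c3Oc4cc(OCc9ccccc9)c(Oc5cc(OCc9ccccc9)c(OCc9ccccc9)c(OCc9ccccc9)c5)c(OCc9ccccc9)c4)c2)c(OCc9ccccc9)c6 | intermediate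
41 | A–G heptamer aldehyde (CHO at A C4) | O=Cc7cc(OCc9ccccc9)c(Oc6cc(OCc9ccccc9)c(Oc1cc(OCc9ccccc9)c(OCc9ccccc9)c(OCc9ccccc9)c1Oc2cc(OCc9ccccc9)c(OCc9ccccc9)c(Oc3cc(OCc9ccccc9)c(OCc9ccccc9)c(OCc9ccccc9)c3Oc4cc(OCc9ccccc9)c(Oc5cc(OCc9ccccc9)c(OCc9ccccc9)c(OCc9ccccc9)c5)c(OCc9ccccc9)c4)c2)c(OCc9ccccc9)c6)c(OCc9ccccc9)c7 | intermediate
42 | A–G heptamer formate (OCHO at A C4) | O=COc7cc(OCc9ccccc9)c(Oc6cc(OCc9ccccc9)c(Oc1cc(OCc9ccccc9)c(OCc9ccccc9)c(OCc9ccccc9)c1Oc2cc(OCc9ccccc9)c(OCc9ccccc9)c(Oc3cc(OCc9ccccc9)c(OCc9ccccc9)c(OCc9ccccc9)c3Oc4cc(OCc9ccccc9)c(Oc5cc(OCc9ccccc9)c(OCc9ccccc9)c(OCc9ccccc9)c5)c(OCc9ccccc9)c4)c2)c(OCc9ccccc9)c6)c(OCc9ccccc9)c7 | intermediate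
43 | A–G heptamer phenol (OH at A C4, seventeen benzyl ethers) | Oc7cc(OCc9ccccc9)c(Oc6cc(OCc9ccccc9)c(Oc1cc(OCc9ccccc9)c(OCc9ccccc9)c(OCc9ccccc9)c1Oc2cc(OCc9ccccc9)c(OCc9ccccc9)c(Oc3cc(OCc9ccccc9)c(OCc9ccccc9)c(OCc9ccccc9)c3Oc4cc(OCc9ccccc9)c(Oc5cc(OCc9ccccc9)c(OCc9ccccc9)c(OCc9ccccc9)c5)c(OCc9ccccc9)c4)c2)c(OCc9ccccc9)c6)c(OCc9ccccc9)c7 | intermediate
44 | CNP0130704.0 | Oc1cc(O)c(Oc2cc(O)c(Oc3cc(O)c(O)c(O)c3Oc3cc(O)c(O)c(Oc4cc(O)c(O)c(O)c4Oc4cc(O)c(Oc5cc(O)c(O)c(O)c5)c(O)c4)c3)c(O)c2)c(O)c1 | target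

**Totals**
Total step count: 25.
Longest linear sequence: 19 steps (5 → 6 → 8 → 9 → 11 → 14 → 20 → 21 → 22 → 24 → 26 → 29 → 31 → 32 → 34 → 38 → 40 → 41 → 43 → 44).

**Steps most likely to fail**

Step 8. The ylide may attack silicon and return pyranone 4. It may add at C4, or decay before it meets the pyrylium ion. The open-chain dienal may also polymerise instead of closing. The fallback uses known chemistry, sets out from phenol 11 and comes back at 21. Purchased 5-bromo-1,2,3-trimethoxybenzene F1 is demethylated with BBr3 to 5-bromobenzene-1,2,3-triol F2. This is benzylated (BnBr, K2CO3, DMF) to 5-bromo-1,2,3-tris(benzyloxy)benzene F3. The unhindered bromide is then joined to the flanked phenol 11 by Ullmann coupling (CuI, picolinic acid, K3PO4, DMSO, 90 °C). This gives 21 directly, and steps 9 and 1–2 are no longer needed.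

Step 21. The doubly flanked C–Br bond may react too slowly with a copper phenoxide that itself carries a bulky ortho aryloxy group. Hydrodebromination of the bromide and oxidative decay of the phenoxide would then overtake coupling. The fallback replaces copper catalysis by metal-free ligand coupling at trivalent iodine; it sets out from 37 and 34 and comes back at 38. Miyaura-type borylation of 37 (B2(OH)4, Pd(OAc)2, XPhos, KOAc, EtOH, 80 °C) gives [2,6-bis(benzyloxy)-4-formylphenyl]boronic acid F4. Treatment with 4-MeOC6H4I(OAc)2 and BF3·OEt2 in CH2Cl2, then aqueous NaBF4, gives [2,6-bis(benzyloxy)-4-formylphenyl](4-methoxyphenyl)iodonium tetrafluoroborate F5. The potassium phenoxide of 34 (KOt-Bu, THF) should then take over the electron-poorer, doubly ortho-substituted aryl group of the salt and give 38.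

Step 7. The chloromethyl ether may be consumed by a second phenoxide to give the bis(aryloxy)methane, or it may hydrolyse during handling. The fallback goes through an O,S-acetal, sets out from 11 and comes back at 13. Alkylation of 11 with ClCH2SMe (NaH, NaI, DMF) gives 5-(allyloxy)-1,3-bis(benzyloxy)-2-[(methylsulfanyl)methoxy]benzene F6. Cleavage with SO2Cl2 in CH2Cl2 at −78 to 0 °C then delivers 13, which is quaternised with 12 as before. Excess cyclohexene is present during the cleavage to keep the sulfenyl chloride away from the allyl group.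

**Further compounds**
F1 | step 8 | 5-bromo-1,2,3-trimethoxybenzene (purchased) | COc1cc(Br)cc(OC)c1OC
F2 | step 8 | 5-bromobenzene-1,2,3-triol | Oc1cc(Br)cc(O)c1O
F3 | step 8 | 5-bromo-1,2,3-tris(benzyloxy)benzene | Brc1cc(OCc9ccccc9)c(OCc9ccccc9)c(OCc9ccccc9)c1
F4 | step 21 | [2,6-bis(benzyloxy)-4-formylphenyl]boronic acid | O=Cc1cc(OCc9ccccc9)c(B(O)O)c(OCc9ccccc9)c1
F5 | step 21 | [2,6-bis(benzyloxy)-4-formylphenyl](4-methoxyphenyl)iodonium tetrafluoroborate | O=Cc1cc(OCc9ccccc9)c([I+]c2ccc(OC)cc2)c(OCc9ccccc9)c1.F[B-](F)(F)F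
F6 | step 7 | 5-(allyloxy)-1,3-bis(benzyloxy)-2-[(methylsulfanyl)methoxy]benzene | C=CCOc1cc(OCc9ccccc9)c(OCSC)c(OCc9ccccc9)c1
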